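**Plan**

- Retrosynthesis: cut the aryl ether bond O–C1' (Mitsunobu coupling with scopoletin), then C1'–C2' and C3'–CH3 together (methylalumination–hydroxymethylation of a terminal alkyne), then C3'–C4' (acetylide addition to a Weinreb amide made from 5,5-dimethylbutyrolactone).
- Enabling feature: the E-trisubstituted C2'=C3' alkene has its C3' methyl cis to C1', which is what syn addition of CH3 and a one-carbon electrophile across a terminal alkyne attached to C4' leaves behind. The benzene and pyranone rings of the coumarin arrive intact in scopoletin.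
- Forward: the acyclic chain is assembled from C8'–C4' (lactone), C3'/C2' (alkyne), then 3'-CH3 and C1' (key step), and is finally joined to O7 of scopoletin. No ring is formed anywhere in the route.
- Stereochemistry: C4' (R) comes from asymmetric transfer hydrogenation of the ynone with RuCl[(R,R)-TsDPEN](p-cymene). The E geometry comes from syn carbometalation and retentive trapping. Both are carried unchanged to the target.

Key step: step 7

Remark: the side chain is numbered C1' (OCH2) to C8'; the target is (2'E,4'R) as its SMILES specifies, and the (R,R)-ligand is assumed to give the (R)-carbinol by analogy with aryl ketones, where the (S,S)-ligand gives the (S)-alcohol and the alkynyl group plays the part of the aryl group.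

**Step 1**
Reactants: 1 5,5-dimethyldihydrofuran-2(3H)-one
Product: 2 4-hydroxy-N-methoxy-N,4-dimethylpentanamide
Conditions: Me2AlCl, MeNH(OMe)·HCl, CH2Cl2, 0 °C → rt; aq. KNaC4H4O6 (potassium sodium tartrate), 0 °C; crude product used at once
Reagents that add atoms: N,O-dimethylhydroxylamine hydrochloride, CNOC.Cl
Why: Weinreb-type aminolysis of a lactone, in which Cl2AlN(OMe)Me formed in the flask attacks the acyl carbon and the strong Al–O bond holds the released tertiary alkoxide, so the hydroxy amide should survive a neutral work-up.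

**Step 2**
Reactants: 2 4-hydroxy-N-methoxy-N,4-dimethylpentanamide
Product: 3 N-methoxy-N,4-dimethyl-4-(triethylsilyloxy)pentanamide
Conditions: TESOTf, 2,6-lutidine, CH2Cl2, −78 → 0 °C
Reagents that add atoms: triethylsilyl trifluoromethanesulfonate, CC[Si](CC)(CC)OS(=O)(=O)C(F)(F)F
Why: Silyl triflate with 2,6-lutidine is the standard silylation of a hindered tertiary alcohol, and capping the hydroxyl immediately closes the path back to lactone 1.

**Step 3**
Reactants: 3 N-methoxy-N,4-dimethyl-4-(triethylsilyloxy)pentanamide; 4 ethynyltrimethylsilane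
Product: 6 6-methyl-6-(triethylsilyloxy)-1-(trimethylsilyl)hept-1-yn-3-one, via lithium (trimethylsilyl)acetylide 5 (not isolated)
Conditions: 4, n-BuLi, THF, −78 °C; then 3, −78 → −20 °C; inverse quench into cold aq. NH4Cl
Reagents that add atoms: ethynyltrimethylsilane (4), C#C[Si](C)(C)C
Why: Weinreb ketone synthesis, in which the lithium acetylide adds once to give a chelated tetrahedral adduct that releases the ynone only on work-up, so the C3'–C4' bond forms without over-addition.

**Step 4**
Reactants: 6 6-methyl-6-(triethylsilyloxy)-1-(trimethylsilyl)hept-1-yn-3-one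
Product: 7 (R)-6-methyl-6-(triethylsilyloxy)-1-(trimethylsilyl)hept-1-yn-3-ol
Conditions: Ru[(R,R)-TsDPEN](p-cymene) (2 mol%, generated from RuCl[(R,R)-TsDPEN](p-cymene) and KOH), i-PrOH, rt
Reagents that add atoms: none
Why: Noyori asymmetric transfer hydrogenation of an α,β-acetylenic ketone, in which the Ru–H/N–H complex recognises the alkynyl group as the π-substituent and the (R,R)-ligand should deliver hydride to the carbonyl face that gives the (R)-carbinol at C4', while neutral 2-propanol as hydrogen donor leaves both silyl groups untouched.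

**Step 5**
Reactants: 7 (R)-6-methyl-6-(triethylsilyloxy)-1-(trimethylsilyl)hept-1-yn-3-ol
Product: 8 (R)-3-(tert-butyldimethylsilyloxy)-6-methyl-6-(triethylsilyloxy)-1-(trimethylsilyl)hept-1-yne
Conditions: TBSCl, imidazole, DMF, 0 °C → rt
Reagents that add atoms: tert-butyldimethylsilyl chloride, CC(C)(C)[Si](C)(C)Cl
Why: Imidazole-promoted silylation of a secondary propargylic alcohol is routine, does not touch the C–O bond of the stereocentre, and masks the C4' hydroxyl for the later etherification.

**Step 6**
Reactants: 8 (R)-3-(tert-butyldimethylsilyloxy)-6-methyl-6-(triethylsilyloxy)-1-(trimethylsilyl)hept-1-yne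
Product: 9 (R)-3-(tert-butyldimethylsilyloxy)-6-methyl-6-(triethylsilyloxy)hept-1-yne
Conditions: K2CO3, MeOH, rt
Reagents that add atoms: none
Why: Base-catalysed methanolysis cleaves only the silicon–C(sp) bond, since both silyl ethers are stable to K2CO3/MeOH and the C4' hydrogen is not acidic enough to epimerise.

**Step 7**
Reactants: 9 (R)-3-(tert-butyldimethylsilyloxy)-6-methyl-6-(triethylsilyloxy)hept-1-yne; 10 trimethylaluminium; 11 formaldehyde (used as paraformaldehyde)
Product: 14 (R,E)-4-(tert-butyldimethylsilyloxy)-3,7-dimethyl-7-(triethylsilyloxy)oct-2-en-1-ol, via alkenyldimethylalane 12 (not isolated), via lithium butyl(dimethyl)alkenylalanate 13 (not isolated)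
Conditions: AlMe3 (3 equiv), Cp2ZrCl2 (0.25 equiv), H2O (1 equiv), CH2Cl2, −20 → 0 °C; volatiles removed in vacuo; n-BuLi, hexane/THF, −78 → 0 °C; (CH2O)n, THF, 0 °C → rt; aq. KNaC4H4O6
Reagents that add atoms: trimethylaluminium (10), C[Al](C)C; formaldehyde from paraformaldehyde (11), C=O
Why: Cp2Zr(CH3)Cl, formed from Cp2ZrCl2 and AlMe3 and activated by aluminium Lewis acids including (MeAlO)n from the added water, adds its Zr–CH3 bond across the terminal alkyne in a concerted four-centre syn fashion, methyl to the internal carbon (C3') and metal to the terminal carbon (C2'), and Zr-to-Al exchange gives alane 12 and returns the catalyst. n-BuLi converts 12 into the more nucleophilic alanate 13, whose alkenyl group attacks formaldehyde with retention at C2' to make the C1'–C2' bond. The closest known reaction type is the Negishi zirconium-catalysed methylalumination of terminal alkynes with formaldehyde trapping of the alanate, an established entry to E-3-methylalk-2-en-1-ols. No ring is closed and no stereocentre is created; the only stereochemical element formed is the E alkene, fixed by the syn addition and the retentive trapping. The step needs regioselectivity and syn stereospecificity: the first is secured by the terminal alkyne together with the branched, silyloxy-bearing C4' that keeps the metal at the unhindered terminus, the second by the concerted mechanism. C4' carries no acidic hydrogen and its oxygen is masked as a bulky silyl ether, so the centre should pass through unchanged.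

**Step 8**
Reactants: 14 (R,E)-4-(tert-butyldimethylsilyloxy)-3,7-dimethyl-7-(triethylsilyloxy)oct-2-en-1-ol; 15 scopoletin (7-hydroxy-6-methoxy-2H-chromen-2-one)
Product: 16 7-{[(2E,4R)-4-(tert-butyldimethylsilyloxy)-3,7-dimethyl-7-(triethylsilyloxy)oct-2-en-1-yl]oxy}-6-methoxy-2H-chromen-2-one
Conditions: PPh3, DIAD, THF, 0 °C → rt
Reagents that add atoms: scopoletin (15), COc1cc2ccc(=O)oc2cc1O
Why: Mitsunobu etherification, in which the acidic 7-hydroxyl of the coumarin protonates the PPh3/DIAD betaine and its phenoxide displaces the primary allylic alkoxyphosphonium group by SN2 at C1', leaving the E alkene and C4' untouched while the silylated secondary and tertiary oxygens cannot compete.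

**Step 9**
Reactants: 16 7-{[(2E,4R)-4-(tert-butyldimethylsilyloxy)-3,7-dimethyl-7-(triethylsilyloxy)oct-2-en-1-yl]oxy}-6-methoxy-2H-chromen-2-one
Product: 17 7-{[(2E,4R)-4,7-dihydroxy-3,7-dimethyloct-2-en-1-yl]oxy}-6-methoxy-2H-chromen-2-one
Conditions: HF·pyridine, pyridine, THF, 0 °C → rt
Reagents that add atoms: none
Why: Fluoride-mediated desilylation driven by Si–F bond formation should cleave both the secondary TBS and the tertiary TES ether, and buffering with excess pyridine should keep the medium mild enough for the allyl aryl ether, the allylic alcohol and the coumarin lactone.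

**Compound list**

1 | 5,5-dimethyldihydrofuran-2(3H)-one | CC1(C)CCC(=O)O1 | starting material
2 | 4-hydroxy-N-methoxy-N,4-dimethylpentanamide | CON(C)C(=O)CCC(C)(C)O | intermediate
3 | N-methoxy-N,4-dimethyl-4-(triethylsilyloxy)pentanamide | CON(C)C(=O)CCC(C)(C)O[Si](CC)(CC)CC | intermediate
4 | ethynyltrimethylsilane | C#C[Si](C)(C)C | starting material
5 | lithium (trimethylsilyl)acetylide | [Li]C#C[Si](C)(C)C | intermediate
6 | 6-methyl-6-(triethylsilyloxy)-1-(trimethylsilyl)hept-1-yn-3-one | C[Si](C)(C)C#CC(=O)CCC(C)(C)O[Si](CC)(CC)CC | intermediate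
7 | (R)-6-methyl-6-(triethylsilyloxy)-1-(trimethylsilyl)hept-1-yn-3-ol | C[Si](C)(C)C#C[C@H](O)CCC(C)(C)O[Si](CC)(CC)CC | intermediate
8 | (R)-3-(tert-butyldimethylsilyloxy)-6-methyl-6-(triethylsilyloxy)-1-(trimethylsilyl)hept-1-yne | C[Si](C)(C)C#C[C@H](O[Si](C)(C)C(C)(C)C)CCC(C)(C)O[Si](CC)(CC)CC | intermediate
9 | (R)-3-(tert-butyldimethylsilyloxy)-6-methyl-6-(triethylsilyloxy)hept-1-yne | C#C[C@H](O[Si](C)(C)C(C)(C)C)CCC(C)(C)O[Si](CC)(CC)CC | intermediate
10 | trimethylaluminium | C[Al](C)C | starting material
11 | formaldehyde (used as paraformaldehyde) | C=O | starting material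
12 | [(1E,3R)-3-(tert-butyldimethylsilyloxy)-2,6-dimethyl-6-(triethylsilyloxy)hept-1-en-1-yl]dimethylalane | C[Al](C)/C=C(\C)[C@H](O[Si](C)(C)C(C)(C)C)CCC(C)(C)O[Si](CC)(CC)CC | intermediate
13 | lithium butyl[(1E,3R)-3-(tert-butyldimethylsilyloxy)-2,6-dimethyl-6-(triethylsilyloxy)hept-1-en-1-yl]dimethylalanate | [Li+].CCCC[Al-](C)(C)/C=C(\C)[C@H](O[Si](C)(C)C(C)(C)C)CCC(C)(C)O[Si](CC)(CC)CC | intermediate
14 | (R,E)-4-(tert-butyldimethylsilyloxy)-3,7-dimethyl-7-(triethylsilyloxy)oct-2-en-1-ol | OC/C=C(\C)[C@H](O[Si](C)(C)C(C)(C)C)CCC(C)(C)O[Si](CC)(CC)CC | intermediate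
15 | scopoletin (7-hydroxy-6-methoxy-2H-chromen-2-one) | COc1cc2ccc(=O)oc2cc1O | starting material
16 | 7-{[(2E,4R)-4-(tert-butyldimethylsilyloxy)-3,7-dimethyl-7-(triethylsilyloxy)oct-2-en-1-yl]oxy}-6-methoxy-2H-chromen-2-one | COc1cc2ccc(=O)oc2cc1OC/C=C(\C)[C@H](O[Si](C)(C)C(C)(C)C)CCC(C)(C)O[Si](CC)(CC)CC | intermediate
17 | 7-{[(2E,4R)-4,7-dihydroxy-3,7-dimethyloct-2-en-1-yl]oxy}-6-methoxy-2H-chromen-2-one | COc1cc2ccc(=O)oc2cc1OC/C=C(\C)[C@H](O)CCC(C)(C)O | target

**Step count and risks**

Total step count: 9. Longest linear sequence: 9 steps (1 → 17).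

Steps most likely to fail:

1. Step 7. The alkenyl–aluminium bond may be protonated before the heterogeneous paraformaldehyde reacts, leaving the alkene without C1', and carbometalation beside the bulky C4' substituent may be slow, so the one-flask sequence stalls between its two bond formations. Fallback, setting out from 9: the same methylalumination is terminated with I2 (THF, −30 °C) to give the isolable and purifiable (R,E)-3-(tert-butyldimethylsilyloxy)-1-iodo-2,6-dimethyl-6-(triethylsilyloxy)hept-1-ene F1. Iodine–lithium exchange (t-BuLi, Et2O, −78 °C) then gives [(1E,3R)-3-(tert-butyldimethylsilyloxy)-2,6-dimethyl-6-(triethylsilyloxy)hept-1-en-1-yl]lithium F2, which is hydroxymethylated with monomeric formaldehyde from cracked paraformaldehyde. C1' is thus introduced in a separate homogeneous operation on a purified intermediate, and the route is rejoined at 14.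

2. Step 1. The γ-hydroxy amide may re-close to the lactone during work-up, concentration or silylation, helped by the gem-dimethyl group. Fallback, setting out from 1, which avoids any γ-hydroxy acyl derivative: LiAlH4 (THF, 0 °C) should give 4-methylpentane-1,4-diol F3, and TESOTf/2,6-lutidine the bis-ether 4-methyl-1,4-bis(triethylsilyloxy)pentane F4. Swern conditions ((COCl)2, DMSO, Et3N, −78 → −30 °C) oxidise the primary triethylsilyl ether directly and leave the tertiary one, giving 4-methyl-4-(triethylsilyloxy)pentanal F5. Addition of lithium (trimethylsilyl)acetylide 5 gives racemic 6-methyl-6-(triethylsilyloxy)-1-(trimethylsilyl)hept-1-yn-3-ol F6, and MnO2 (CH2Cl2, rt) oxidises this to the ynone. The route is rejoined at 6, before the stereocentre is set.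

3. Step 8. The allylic alkoxyphosphonium intermediate may undergo SN2' attack at C3' or elimination to a diene, and sparingly soluble scopoletin may slow the productive coupling. Fallback, setting out from 14: an Appel reaction (CBr4, PPh3, CH2Cl2, 0 °C) gives (R,E)-1-bromo-4-(tert-butyldimethylsilyloxy)-3,7-dimethyl-7-(triethylsilyloxy)oct-2-ene F7. Williamson etherification of scopoletin 15 with this primary allylic bromide (K2CO3, acetone, rt) then rejoins the route at 16.

**Further compounds**

F1 | step 7 | (R,E)-3-(tert-butyldimethylsilyloxy)-1-iodo-2,6-dimethyl-6-(triethylsilyloxy)hept-1-ene | I/C=C(\C)[C@H](O[Si](C)(C)C(C)(C)C)CCC(C)(C)O[Si](CC)(CC)CC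
F2 | step 7 | [(1E,3R)-3-(tert-butyldimethylsilyloxy)-2,6-dimethyl-6-(triethylsilyloxy)hept-1-en-1-yl]lithium | [Li]/C=C(\C)[C@H](O[Si](C)(C)C(C)(C)C)CCC(C)(C)O[Si](CC)(CC)CC
F3 | step 1 | 4-methylpentane-1,4-diol | CC(C)(O)CCCO
F4 | step 1 | 4-methyl-1,4-bis(triethylsilyloxy)pentane | CC[Si](CC)(CC)OCCCC(C)(C)O[Si](CC)(CC)CC
F5 | step 1 | 4-methyl-4-(triethylsilyloxy)pentanal | O=CCCC(C)(C)O[Si](CC)(CC)CC
F6 | step 1 | racemic 6-methyl-6-(triethylsilyloxy)-1-(trimethylsilyl)hept-1-yn-3-ol | C[Si](C)(C)C#CC(O)CCC(C)(C)O[Si](CC)(CC)CC
F7 | step 8 | (R,E)-1-bromo-4-(tert-butyldimethylsilyloxy)-3,7-dimethyl-7-(triethylsilyloxy)oct-2-ene | BrC/C=C(\C)[C@H](O[Si](C)(C)C(C)(C)C)CCC(C)(C)O[Si](CC)(CC)CC
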